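The 1,2-dioxane is numbered O1, O2, ketal carbon C3, C4, C5, C6, with Ca the acetic acid methylene on C6. Its O1–C6–Ca–CO2H array is traced back to a terminal C6=Ca alkene that takes up a peroxide oxygen at C6 and a carbonyl carbon at Ca. A ligand-controlled, palladium-catalysed peroxycyclisation–methoxycarbonylation of an acyclic methoxy hydroperoxy ketal closes the ring, makes the O1–C6 and Ca–carbonyl bonds and sets C6 in one operation; ketal centre C3 then settles cis under anomeric control. The precursor is a ketone-derived hydroperoxy ketal with a but-3-enyl arm and a silyl-capped pent-4-ynyl arm. The enyne ketone chain is joined later by Sonogashira coupling.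

Key step: step 4

Remark on locants: the text uses O1, O2, C3 (ketal carbon), C4, C5, C6 and Ca; the systematic names number the ring from the acetate-bearing carbon, so the target is (3S,6R): ketal carbon R, acetate-bearing carbon S, OMe and CH2CO2H cis.

Assumption on the precursor: hydroperoxy ketal 8 is made and used as the racemate (R enantiomer drawn). An acyclic methoxy hydroperoxy ketal that ionises in acidic methanol can lose H2O2 for good, so the plan does not count on epimerising 8. Methanol is limited during the cyclisation, and C3 is corrected after ring closure, where the peroxide is tethered.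

Assumption on the ligand: the sense of induction at C6 cannot be predicted with confidence; the (S,S) ligand is written, and its mirror image would be used if the first experiment shows the opposite sense.

Handling: all peroxides are kept cold, in solution and behind a shield, and are not concentrated to dryness.

Step 1
Reactants: 1 pent-4-enoic acid
Product: 3 N-methoxy-N-methylpent-4-enamide, via acyl imidazole 2 (not isolated)
Conditions: 1,1'-carbonyldiimidazole, CH2Cl2, 23 °C; then MeNH(OMe)·HCl, 23 °C
Reagents that add atoms: N,O-dimethylhydroxylamine hydrochloride, CNOC.Cl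
Why: Amide formation through the acyl imidazole is a standard activation that leaves the alkene untouched and gives the amide needed for a Weinreb ketone synthesis.

Step 2
Reactants: 4 (5-chloropent-1-yn-1-yl)trimethylsilane; 3 N-methoxy-N-methylpent-4-enamide
Product: 7 10-(trimethylsilyl)dec-1-en-9-yn-5-one, via Grignard reagent 5 (not isolated), via chelated hemiaminal 6 (not isolated)
Conditions: 4, Mg, I2 (cat.), THF, reflux; then 3, THF, 0 °C; aq. NH4Cl
Reagents that add atoms: none
Why: Weinreb ketone synthesis: the primary alkylmagnesium chloride adds only once because the magnesium-chelated tetrahedral adduct persists until work-up, and neither the alkene nor the silyl alkyne reacts with the Grignard reagent.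

Step 3
Reactants: 7 10-(trimethylsilyl)dec-1-en-9-yn-5-one
Product: 8 5-hydroperoxy-5-methoxy-10-(trimethylsilyl)dec-1-en-9-yne (racemate; R enantiomer drawn)
Conditions: urea–H2O2, Sc(OTf)3 (10 mol %), MeOH, 23 °C; used promptly
Reagents that add atoms: urea–hydrogen peroxide adduct, NC(N)=O.OO; methanol, CO
Why: Lewis-acid-catalysed peroxyketalisation, a known route from ketones to acyclic methoxy hydroperoxy ketals: Sc(OTf)3 generates the methoxycarbenium ion, which H2O2 captures; no stereocontrol is needed because the racemate is used.

Step 4
Reactants: 8 5-hydroperoxy-5-methoxy-10-(trimethylsilyl)dec-1-en-9-yne (racemate)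
Product: 10 methyl 2-[(3S,6R)-6-methoxy-6-[5-(trimethylsilyl)pent-4-yn-1-yl]-1,2-dioxan-3-yl]acetate, via trans ketal epimer 9 (not isolated)
Conditions: Pd(O2CCF3)2 (10 mol %), (S,S)-2,2'-(propane-2,2-diyl)bis(4-phenyl-4,5-dihydro-1,3-oxazole) (12 mol %), p-benzoquinone (2 equiv), CO (1 atm), MeOH (10 equiv), CH2Cl2, −20 → 0 °C; then TsOH·H2O (5 mol %), MeOH, 0 → 23 °C
Reagents that add atoms: carbon monoxide, [C-]#[O+]; methanol, CO
Why: Proposed new method: Ligated divalent palladium binds the terminal alkene, the hydroperoxide oxygen O1 adds anti to the metal at the internal carbon C6 in a 6-exo-trig closure that forms the 1,2-dioxane, and the primary Ca–Pd bond takes up CO and is cleaved by methanol to the ester, benzoquinone returning the zerovalent palladium to the divalent state. The closest known reaction types are the cyclisation of unsaturated hydroperoxides to 1,2-dioxanes by divalent palladium and the alkoxypalladation–methoxycarbonylation of alkenols to tetrahydropyranyl acetates (enantioselective variants with chiral bis(oxazoline)-type ligands exist for alcohol and phenol nucleophiles); a hydroperoxy ketal has not served as the oxygen nucleophile in such a carbonylative cascade. The new stereocentre C6 is set by the chiral bis(oxazoline) ligand, which selects the alkene face. C3 is not a kinetic problem: a chair transition state with axial OMe and equatorial alkene should lead from the matched enantiomer of 8 straight to 10, and epimer 9 from the other enantiomer is equilibrated by acid in methanol to the anomerically stabilised cis ketal, with the peroxide tethered throughout. The step needs attack at C6 and not at Ca, secured by the monosubstituted alkene (6-exo over 7-endo), and CO insertion faster than β-hydride loss or ketonisation of the β-peroxyalkylpalladium, secured by the CO atmosphere and the single β-hydrogen; the silyl cap keeps the alkyne out of oxidative carbonylation. The main hazards are oxidation of CO or of zerovalent palladium by the hydroperoxide, which low temperature, limited methanol and excess benzoquinone are meant to suppress.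

Step 5
Reactants: 10 methyl 2-[(3S,6R)-6-methoxy-6-[5-(trimethylsilyl)pent-4-yn-1-yl]-1,2-dioxan-3-yl]acetate
Product: 11 methyl 2-[(3S,6R)-6-methoxy-6-(pent-4-yn-1-yl)-1,2-dioxan-3-yl]acetate
Conditions: Bu4NF, AcOH (1:1), THF, 0 °C
Reagents that add atoms: none
Why: Fluoride-induced protodesilylation of an alkynylsilane; the acetic acid buffer keeps the medium non-basic, so the β-peroxy ester cannot open by elimination, and the ketal and ester are untouched.

Step 6
Reactants: 12 dec-9-yn-1-ol
Product: 14 (9E)-10-iododec-9-en-1-ol, via alkenylzirconocene 13 (not isolated)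
Conditions: Cp2Zr(H)Cl (2.3 equiv), THF, 23 °C; then I2, 0 °C
Reagents that add atoms: iodine, II
Why: Hydrozirconation–iodination: syn addition of Zr–H places zirconium on the terminal carbon and iodinolysis proceeds with retention, giving only the E iodoalkene; the extra hydride equivalent is consumed by the free hydroxyl.

Step 7
Reactants: 14 (9E)-10-iododec-9-en-1-ol
Product: 15 (9E)-10-iododec-9-enal
Conditions: Dess–Martin periodinane, CH2Cl2, 23 °C
Reagents that add atoms: none
Why: Dess–Martin oxidation of a primary alcohol stops at the aldehyde under neutral conditions and leaves the alkenyl iodide and its geometry intact.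

Step 8
Reactants: 15 (9E)-10-iododec-9-enal
Product: 16 (10E)-11-iodoundec-10-en-2-ol (racemate)
Conditions: MeMgBr, THF, −78 °C; aq. NH4Cl
Reagents that add atoms: methylmagnesium bromide, C[Mg]Br
Why: Grignard addition to the aldehyde at low temperature is much faster than exchange at the alkenyl iodide; the carbinol centre forms as a racemate and is erased in step 9.

Step 9
Reactants: 16 (10E)-11-iodoundec-10-en-2-ol
Product: 17 (10E)-11-iodoundec-10-en-2-one
Conditions: Dess–Martin periodinane, CH2Cl2, 23 °C
Reagents that add atoms: none
Why: Dess–Martin oxidation of the secondary alcohol gives the methyl ketone without touching the E iodoalkene.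

Step 10
Reactants: 11 methyl 2-[(3S,6R)-6-methoxy-6-(pent-4-yn-1-yl)-1,2-dioxan-3-yl]acetate; 17 (10E)-11-iodoundec-10-en-2-one
Product: 18 methyl 2-[(3S,6R)-6-methoxy-6-[(6E)-15-oxohexadec-6-en-4-yn-1-yl]-1,2-dioxan-3-yl]acetate
Conditions: PdCl2(PPh3)2 (5 mol %), CuI (10 mol %), Et3N, THF (degassed), 23 °C
Reagents that add atoms: none
Why: Sonogashira coupling of a terminal alkyne with an E alkenyl iodide runs at room temperature with retention of alkene geometry; saturated dialkyl peroxides tolerate brief exposure to this catalyst system, and the ketone and ester are inert.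

Step 11
Reactants: 18 methyl 2-[(3S,6R)-6-methoxy-6-[(6E)-15-oxohexadec-6-en-4-yn-1-yl]-1,2-dioxan-3-yl]acetate
Product: 19 2-[(3S,6R)-6-methoxy-6-[(6E)-15-oxohexadec-6-en-4-yn-1-yl]-1,2-dioxan-3-yl]acetic acid
Conditions: pig liver esterase, pH 7 phosphate buffer–acetone, 25 °C; then aq. NaH2PO4 to pH 5
Reagents that add atoms: water, O
Why: Enzymatic ester hydrolysis at neutral pH frees the acid without the base that could open the β-peroxy ester by elimination and without the acid that could disturb the ketal, so both stereocentres are preserved.

Compound list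
1 | pent-4-enoic acid | C=CCCC(=O)O | starting material
2 | 1-(pent-4-enoyl)-1H-imidazole | C=CCCC(=O)n1ccnc1 | intermediate
3 | N-methoxy-N-methylpent-4-enamide | C=CCCC(=O)N(C)OC | intermediate
4 | (5-chloropent-1-yn-1-yl)trimethylsilane | C[Si](C)(C)C#CCCCCl | starting material
5 | [5-(trimethylsilyl)pent-4-yn-1-yl]magnesium chloride | C[Si](C)(C)C#CCCC[Mg]Cl | intermediate
6 | chloromagnesium salt of 5-[methoxy(methyl)amino]-10-(trimethylsilyl)dec-1-en-9-yn-5-ol (chelated tetrahedral adduct) | C=CCCC(O[Mg]Cl)(N(C)OC)CCCC#C[Si](C)(C)C | intermediate
7 | 10-(trimethylsilyl)dec-1-en-9-yn-5-one | C=CCCC(=O)CCCC#C[Si](C)(C)C | intermediate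
8 | 5-hydroperoxy-5-methoxy-10-(trimethylsilyl)dec-1-en-9-yne, racemate, (5R) enantiomer drawn | CO[C@@](CCCC#C[Si](C)(C)C)(CCC=C)OO | intermediate
9 | methyl 2-[(3S,6S)-6-methoxy-6-[5-(trimethylsilyl)pent-4-yn-1-yl]-1,2-dioxan-3-yl]acetate (trans ketal epimer) | CO[C@]1(CCCC#C[Si](C)(C)C)CC[C@@H](CC(=O)OC)OO1 | intermediate
10 | methyl 2-[(3S,6R)-6-methoxy-6-[5-(trimethylsilyl)pent-4-yn-1-yl]-1,2-dioxan-3-yl]acetate (OMe and CH2CO2Me cis) | CO[C@@]1(CCCC#C[Si](C)(C)C)CC[C@@H](CC(=O)OC)OO1 | intermediate
11 | methyl 2-[(3S,6R)-6-methoxy-6-(pent-4-yn-1-yl)-1,2-dioxan-3-yl]acetate | CO[C@@]1(CCCC#C)CC[C@@H](CC(=O)OC)OO1 | intermediate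
12 | dec-9-yn-1-ol | C#CCCCCCCCCO | starting material
13 | (E)-1-[chlorobis(cyclopentadienyl)zirconio]-10-[chlorobis(cyclopentadienyl)zirconiooxy]dec-1-ene | [cH-]1cccc1.[cH-]1cccc1.[cH-]1cccc1.[cH-]1cccc1.Cl[Zr+2]/C=C/CCCCCCCCO[Zr+2]Cl | intermediate
14 | (9E)-10-iododec-9-en-1-ol | OCCCCCCCC/C=C/I | intermediate
15 | (9E)-10-iododec-9-enal | O=CCCCCCCC/C=C/I | intermediate
16 | (10E)-11-iodoundec-10-en-2-ol, racemate | CC(O)CCCCCCC/C=C/I | intermediate
17 | (10E)-11-iodoundec-10-en-2-one | CC(=O)CCCCCCC/C=C/I | intermediate
18 | methyl 2-[(3S,6R)-6-methoxy-6-[(6E)-15-oxohexadec-6-en-4-yn-1-yl]-1,2-dioxan-3-yl]acetate | CO[C@@]1(CCCC#C/C=C/CCCCCCCC(C)=O)CC[C@@H](CC(=O)OC)OO1 | intermediate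
19 | 2-[(3S,6R)-6-methoxy-6-[(6E)-15-oxohexadec-6-en-4-yn-1-yl]-1,2-dioxan-3-yl]acetic acid | CO[C@@]1(CCCC#C/C=C/CCCCCCCC(C)=O)CC[C@@H](CC(=O)O)OO1 | target

Total step count: 11. Longest linear sequence: 7 steps (steps 1, 2, 3, 4, 5, 10, 11 from pent-4-enoic acid); steps 6–9 form a four-step side branch to iodide 17.

Steps most likely to fail

Step 4 (bears the label Proposed new method). What may go wrong: oxidation of CO or of zerovalent palladium by the hydroperoxide with loss of the O–O bond; ketonisation of the β-peroxyalkylpalladium before CO insertion; loss of H2O2 from the acyclic ketal; or poor facial selectivity at C6 if the chair preference of the substrate overrides the ligand. The fallback uses known chemistry and sets out from ketone 7. Cross-metathesis with methyl acrylate (second-generation Hoveyda–Grubbs catalyst, CH2Cl2, 40 °C) should give methyl (2E)-6-oxo-11-(trimethylsilyl)undec-2-en-10-ynoate F1. Peroxyketalisation as in step 3 would give racemic methyl (2E)-6-hydroperoxy-6-methoxy-11-(trimethylsilyl)undec-2-en-10-ynoate F2. Diethylamine in 2,2,2-trifluoroethanol would close the ring by intramolecular oxa-Michael addition of the hydroperoxide to the enoate, giving the racemic cis dioxane ester F3 together with the racemic trans ketal epimer F4. TsOH in methanol would converge F4 on F3, and preparative chromatography on a chiral stationary phase would deliver the (3S,6R) enantiomer, which is compound 10, where the route is rejoined. This gives up the asymmetric induction and half of the material.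

Step 3. What may go wrong: the three-component equilibrium in methanol stalls at partial conversion or drifts toward the dimethyl ketal and the geminal bis-hydroperoxide, and the labile product reverts to ketone on handling. The fallback sets out from ketone 7. Ketalisation with HC(OMe)3 and TsOH (cat.) in methanol gives 5,5-dimethoxy-10-(trimethylsilyl)dec-1-en-9-yne F5, which is isolated. Treatment with a small excess of anhydrous ethereal H2O2 and camphorsulfonic acid (cat.) in Et2O at 0 °C then exchanges one methoxy group for OOH in the absence of bulk methanol and gives 8, where the route is rejoined.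

Step 11. What may go wrong: slow enzymatic turnover of the long lipophilic ester in aqueous buffer, so that prolonged exposure erodes the peroxide or the ketal. The fallback sets out from alkyne ester 11 and moves the ester cleavage ahead of the coupling. Saponification at this compact stage with LiOH·H2O in THF–H2O at 0 °C, then dilute HCl to pH 4, gives 2-[(3S,6R)-6-methoxy-6-(pent-4-yn-1-yl)-1,2-dioxan-3-yl]acetic acid F6. Sonogashira coupling of F6 with iodide 17 under the conditions of step 10, with one more equivalent of Et3N, then gives target 19 directly.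

Further compounds
F1 | step 4 | methyl (2E)-6-oxo-11-(trimethylsilyl)undec-2-en-10-ynoate | COC(=O)/C=C/CCC(=O)CCCC#C[Si](C)(C)C
F2 | step 4 | methyl (2E)-6-hydroperoxy-6-methoxy-11-(trimethylsilyl)undec-2-en-10-ynoate, racemate | COC(=O)/C=C/CCC(OC)(OO)CCCC#C[Si](C)(C)C
F3 | step 4 | racemic cis methyl 2-[6-methoxy-6-[5-(trimethylsilyl)pent-4-yn-1-yl]-1,2-dioxan-3-yl]acetate (10 and its enantiomer) | CO[C@@]1(CCCC#C[Si](C)(C)C)CC[C@@H](CC(=O)OC)OO1.CO[C@]1(CCCC#C[Si](C)(C)C)CC[C@H](CC(=O)OC)OO1
F4 | step 4 | racemic trans methyl 2-[6-methoxy-6-[5-(trimethylsilyl)pent-4-yn-1-yl]-1,2-dioxan-3-yl]acetate (9 and its enantiomer) | CO[C@]1(CCCC#C[Si](C)(C)C)CC[C@@H](CC(=O)OC)OO1.CO[C@@]1(CCCC#C[Si](C)(C)C)CC[C@H](CC(=O)OC)OO1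
F5 | step 3 | 5,5-dimethoxy-10-(trimethylsilyl)dec-1-en-9-yne | COC(CCC=C)(CCCC#C[Si](C)(C)C)OC
F6 | step 11 | 2-[(3S,6R)-6-methoxy-6-(pent-4-yn-1-yl)-1,2-dioxan-3-yl]acetic acid | CO[C@@]1(CCCC#C)CC[C@@H](CC(=O)O)OO1
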